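The γ-lactone is read as the Baeyer–Villiger product of a cyclobutanone, itself the [2+2] adduct of a vinylketene (C12=C6) and a cis alkene (C7=C11); germacrane numbering, C12 the lactone carbonyl, C11 its α-carbon, C6 and C7 the ring-fusion carbons. Done intramolecularly on a seco acid, the cycloaddition forms C12–C11 and C6–C7 and closes the four-membered and the ten-membered ring together. It exploits the all-cis lactone ring (C5, C8, C13 on one face), the signature of a ketene adding to a cis alkene. The alkene sits in a 3,6-dihydro-2H-pyran whose oxygen becomes the C9 hydroxyl; the pyran fixes geometry, regiochemistry and face and is opened late by β-elimination.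

Key step: step 14

Remark: atoms carry germacrane numbers (ring C1–C10, C11/C12 lactone carbons, methyls C13 on C11, C14 on C10, C15 on C4); the SMILES is read as (3S,6R,7S,9S,11R) with a (2R)-2-methylbutanoate, a cis-fused lactone, Z at C1=C10 and E at C4=C5.

Step 1
Reactants: 1 3-{[tert-butyl(dimethyl)silyl]oxy}propanal; 2 ethyl 2-[bis(2,2,2-trifluoroethoxy)phosphoryl]propanoate
Product: 3 ethyl (2Z)-5-{[tert-butyl(dimethyl)silyl]oxy}-2-methylpent-2-enoate
Conditions: KN(SiMe3)2, 18-crown-6, THF, −78 °C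
Reagents that add atoms: none
Why: Still–Gennari variant of the Horner–Wadsworth–Emmons olefination, in which the electron-poor phosphonate with a dissociated potassium counter-ion should give the kinetic (Z)-2-methyl enoate and so fix the cis C1=C10 geometry.

Step 2
Reactants: 3 ethyl (2Z)-5-{[tert-butyl(dimethyl)silyl]oxy}-2-methylpent-2-enoate
Product: 4 (2Z)-5-{[tert-butyl(dimethyl)silyl]oxy}-2-methylpent-2-en-1-ol
Conditions: i-Bu2AlH (2.5 equiv), CH2Cl2, −78 → 0 °C; aq. Rochelle salt
Reagents that add atoms: none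
Why: 1,2-reduction of the conjugated ester by the aluminium hydride should give the allylic alcohol without touching the silyl ether or the alkene geometry.

Step 3
Reactants: 4 (2Z)-5-{[tert-butyl(dimethyl)silyl]oxy}-2-methylpent-2-en-1-ol
Product: 5 (2Z)-5-{[tert-butyl(dimethyl)silyl]oxy}-2-methylpent-2-enal
Conditions: Dess–Martin periodinane, NaHCO3, CH2Cl2, 0 °C
Reagents that add atoms: none
Why: Dess–Martin oxidation under bicarbonate buffer should give the (Z)-enal without acid- or base-mediated isomerisation to the (E)-isomer.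

Step 4
Reactants: 5 (2Z)-5-{[tert-butyl(dimethyl)silyl]oxy}-2-methylpent-2-enal
Product: 6 (4S,5Z)-8-{[tert-butyl(dimethyl)silyl]oxy}-5-methylocta-1,5-dien-4-ol
Conditions: allylB(pin), (S)-TRIP (5 mol %), toluene, −30 °C
Reagents that add atoms: allylboronic acid pinacol ester, C=CCB1OC(C)(C)C(C)(C)O1
Why: chiral phosphoric acid catalysed allylboration through a chair transition state, with the acid enantiomer chosen to deliver allyl to the Si face of the aldehyde, which sets C9 as (S).

Step 5
Reactants: 6 (4S,5Z)-8-{[tert-butyl(dimethyl)silyl]oxy}-5-methylocta-1,5-dien-4-ol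
Product: 7 tert-butyl(dimethyl){[(3Z,5S)-4-methyl-5-(prop-2-en-1-yloxy)octa-3,7-dien-1-yl]oxy}silane
Conditions: NaH, allyl bromide, Bu4NI (cat.), THF, 0 → 23 °C
Reagents that add atoms: allyl bromide, C=CCBr
Why: Williamson ether synthesis of the secondary alkoxide with a reactive allylic bromide.

Step 6
Reactants: 7 tert-butyl(dimethyl){[(3Z,5S)-4-methyl-5-(prop-2-en-1-yloxy)octa-3,7-dien-1-yl]oxy}silane
Product: 8 tert-butyl{[(3Z)-4-[(2S)-3,6-dihydro-2H-pyran-2-yl]pent-3-en-1-yl]oxy}dimethylsilane
Conditions: second-generation Grubbs catalyst RuCl2(=CHPh)(PCy3)(H2IMes) (2 mol %), CH2Cl2, 40 °C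
Reagents that add atoms: none
Why: ring-closing metathesis of the two terminal alkenes should close the six-membered dihydropyran, whose ring alkene C7=C11 is necessarily cis, while the trisubstituted alkene stays out of the reaction.

Step 7
Reactants: 8 tert-butyl{[(3Z)-4-[(2S)-3,6-dihydro-2H-pyran-2-yl]pent-3-en-1-yl]oxy}dimethylsilane
Product: 9 (3Z)-4-[(2S)-3,6-dihydro-2H-pyran-2-yl]pent-3-en-1-ol
Conditions: Bu4NF, THF, 0 °C
Reagents that add atoms: none
Why: fluoride-mediated cleavage of the primary silyl ether.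

Step 8
Reactants: 9 (3Z)-4-[(2S)-3,6-dihydro-2H-pyran-2-yl]pent-3-en-1-ol
Product: 10 (3Z)-4-[(2S)-3,6-dihydro-2H-pyran-2-yl]pent-3-enal
Conditions: Dess–Martin periodinane, NaHCO3, CH2Cl2, 0 °C; used at once
Reagents that add atoms: none
Why: Dess–Martin oxidation is non-basic, so the β,γ-double bond should not move into conjugation with the new aldehyde.

Step 9
Reactants: 11 pent-3-yn-1-ol
Product: 12 tert-butyl(dimethyl)(pent-3-yn-1-yloxy)silane
Conditions: t-BuMe2SiCl, imidazole, CH2Cl2, 23 °C
Reagents that add atoms: tert-butyldimethylsilyl chloride, CC(C)(C)[Si](C)(C)Cl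
Why: standard silylation of the primary alcohol.

Step 10
Reactants: 12 tert-butyl(dimethyl)(pent-3-yn-1-yloxy)silane; 10 (3Z)-4-[(2S)-3,6-dihydro-2H-pyran-2-yl]pent-3-enal
Product: 15 (2Z,5S,6E)-9-{[tert-butyl(dimethyl)silyl]oxy}-2-[(2S)-3,6-dihydro-2H-pyran-2-yl]-6-methylnona-2,6-dien-5-ol, via alkenylzirconocene 13 (not isolated), via alkenylzinc 14 (not isolated)
Conditions: Cp2Zr(H)Cl, CH2Cl2, 23 °C; Me2Zn, toluene, −65 °C; (+)-MIB (10 mol %), then 10, −30 → 0 °C
Reagents that add atoms: none
Why: syn hydrozirconation should place zirconium on the methyl-bearing alkyne carbon, zirconium-to-zinc transmetalation gives the (E)-alkenylzinc, and the amino alcohol catalysed addition should occur on the Re face of the aldehyde under ligand control, which sets C3 as (S) and C4=C5 as E.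

Step 11
Reactants: 15 (2Z,5S,6E)-9-{[tert-butyl(dimethyl)silyl]oxy}-2-[(2S)-3,6-dihydro-2H-pyran-2-yl]-6-methylnona-2,6-dien-5-ol; 16 (2R)-2-methylbutanoic acid
Product: 17 (2Z,5S,6E)-9-{[tert-butyl(dimethyl)silyl]oxy}-2-[(2S)-3,6-dihydro-2H-pyran-2-yl]-6-methylnona-2,6-dien-5-yl (2R)-2-methylbutanoate
Conditions: EDC·HCl, DMAP (0.2 equiv), CH2Cl2, 0 → 23 °C
Reagents that add atoms: none
Why: Steglich-type carbodiimide esterification of the secondary allylic alcohol, mild enough to leave the α-stereocentre of the acid untouched.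

Step 12
Reactants: 17 (2Z,5S,6E)-9-{[tert-butyl(dimethyl)silyl]oxy}-2-[(2S)-3,6-dihydro-2H-pyran-2-yl]-6-methylnona-2,6-dien-5-yl (2R)-2-methylbutanoate
Product: 18 (2Z,5S,6E)-2-[(2S)-3,6-dihydro-2H-pyran-2-yl]-9-hydroxy-6-methylnona-2,6-dien-5-yl (2R)-2-methylbutanoate
Conditions: HF·pyridine, pyridine, THF, 0 → 23 °C
Reagents that add atoms: none
Why: buffered fluoride desilylation should free the primary alcohol without harming the allylic ester.

Step 13
Reactants: 18 (2Z,5S,6E)-2-[(2S)-3,6-dihydro-2H-pyran-2-yl]-9-hydroxy-6-methylnona-2,6-dien-5-yl (2R)-2-methylbutanoate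
Product: 20 (3E,5S,7Z)-8-[(2S)-3,6-dihydro-2H-pyran-2-yl]-4-methyl-5-{[(2R)-2-methylbutanoyl]oxy}nona-3,7-dienoic acid, via aldehyde 19 (not isolated)
Conditions: TEMPO (20 mol %), PhI(OAc)2 (2.2 equiv), MeCN/pH 7 buffer, 23 °C
Reagents that add atoms: water, O
Why: oxoammonium oxidation in water takes the primary alcohol through the aldehyde hydrate to the acid under neutral conditions that should leave the β,γ-alkene in place.

Step 14
Reactants: 20 (3E,5S,7Z)-8-[(2S)-3,6-dihydro-2H-pyran-2-yl]-4-methyl-5-{[(2R)-2-methylbutanoyl]oxy}nona-3,7-dienoic acid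
Product: 23 tricyclic cyclobutanone (cyclobutanone fused cis to the new ten-membered ring at C6–C7 and to the pyran at C7–C11), via acid chloride 21 (not isolated), via vinylketene 22 (not isolated)
Conditions: Me2C=C(Cl)NMe2, CH2Cl2, 0 °C; then addition over 12 h to i-Pr2NEt (5 equiv), toluene, 110 °C, final 1 mM
Reagents that add atoms: none
Why: Proposed new method: the amine takes HCl from acid chloride 21 to give vinylketene 22, whose carbonyl carbon C12 bonds to C11 of the pyran alkene while C6 bonds to C7 in a concerted but asynchronous thermal [2+2] cycloaddition; the closest known reaction types are the intramolecular vinylketene–alkene cycloaddition, so far used to close five- to seven-membered rings, and the high-dilution macrocyclisation of ketenes by dimerisation. The cyclobutanone closes by the [2+2] itself and the ten-membered carbocycle closes with the C6–C7 bond in the fused mode, spanning C9 and C7 of the pyran; the trans C4=C5 bond rules out any smaller ring and the cis C1=C10 bond folds the chain back. C7 and C11 should come out cis because the ring alkene is cis and reacts suprafacially, and their absolute sense follows from C9 because the chain delivers the ketene to the pyran face that carries it (the opposite face would need a trans-1,3-bridged ring). C6 is set by the usual ketene approach, which leaves the larger ketene substituent C5 cis to the alkene substituent C8 and is also the cis fusion of the new ring. The step needs C12-to-C11 regioselectivity, which the allylic ring oxygen secures by disfavouring positive charge at C11 (so the charge develops at C7) together with ten- over eleven-membered closure, and it must outrun ketene dimerisation, which slow addition at 1 mM addresses.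

Step 15
Reactants: 23 tricyclic cyclobutanone
Product: 24 tricyclic lactone (oxygen inserted between C12 and C6; pyran intact)
Conditions: 30% aq. H2O2, AcOH, 0 °C
Reagents that add atoms: hydrogen peroxide, OO
Why: Baeyer–Villiger oxidation, driven by ring strain, in which the allylic and more electron-rich C6 should migrate with retention in preference to C11 (deactivated by its CH2–O substituent), under conditions too mild to epoxidise the alkenes.

Step 16
Reactants: 24 tricyclic lactone
Product: 26 (1(10)Z,4E)-9-hydroxy-3-{[(2R)-2-methylbutanoyl]oxy}germacra-1(10),4,11(13)-trien-12,6-olide (cis-fused), via lithium enolate 25 (not isolated)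
Conditions: LiN(SiMe3)2 (1.05 equiv), THF, −78 → −30 °C; AcOH, −78 °C
Reagents that add atoms: none
Why: E1cB β-elimination (retro-oxa-Michael), in which the lactone should be deprotonated at C11 in preference to the less acidic acyclic ester and the enolate expels the ring oxygen from C13, opening the pyran to the α-methylene lactone and the free C9 hydroxyl, with a cold acidic quench to prevent re-closure.

Step 17
Reactants: 26 (1(10)Z,4E)-9-hydroxy-3-{[(2R)-2-methylbutanoyl]oxy}germacra-1(10),4,11(13)-trien-12,6-olide (cis-fused)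
Product: 27 (3S,6R,7S,9S,11R,1(10)Z,4E)-9-hydroxy-3-{[(2R)-2-methylbutanoyl]oxy}germacra-1(10),4-dien-12,6-olide (CNP0276536.2)
Conditions: H2 (1 atm), RhCl(PPh3)3 (10 mol %), benzene, 23 °C
Reagents that add atoms: none
Why: homogeneous hydrogenation should select the 1,1-disubstituted conjugated alkene over the trisubstituted ring alkenes and add hydrogen to C11 from the open lactone face opposite C5 and C8, which places the C13 methyl cis to both and sets C11 as (R).

Compound list
1 | 3-{[tert-butyl(dimethyl)silyl]oxy}propanal | O=CCCO[Si](C)(C)C(C)(C)C | starting material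
2 | ethyl 2-[bis(2,2,2-trifluoroethoxy)phosphoryl]propanoate | CCOC(=O)C(C)P(=O)(OCC(F)(F)F)OCC(F)(F)F | starting material
3 | ethyl (2Z)-5-{[tert-butyl(dimethyl)silyl]oxy}-2-methylpent-2-enoate | CC(C)(C)[Si](C)(C)OCC/C=C(/C)C(=O)OCC | intermediate
4 | (2Z)-5-{[tert-butyl(dimethyl)silyl]oxy}-2-methylpent-2-en-1-ol | CC(C)(C)[Si](C)(C)OCC/C=C(/C)CO | intermediate
5 | (2Z)-5-{[tert-butyl(dimethyl)silyl]oxy}-2-methylpent-2-enal | CC(C)(C)[Si](C)(C)OCC/C=C(/C)C=O | intermediate
6 | (4S,5Z)-8-{[tert-butyl(dimethyl)silyl]oxy}-5-methylocta-1,5-dien-4-ol | CC(C)(C)[Si](C)(C)OCC/C=C(/C)[C@@H](O)CC=C | intermediate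
7 | tert-butyl(dimethyl){[(3Z,5S)-4-methyl-5-(prop-2-en-1-yloxy)octa-3,7-dien-1-yl]oxy}silane | CC(C)(C)[Si](C)(C)OCC/C=C(/C)[C@@H](OCC=C)CC=C | intermediate
8 | tert-butyl{[(3Z)-4-[(2S)-3,6-dihydro-2H-pyran-2-yl]pent-3-en-1-yl]oxy}dimethylsilane | CC(C)(C)[Si](C)(C)OCC/C=C(/C)[C@@H]1CC=CCO1 | intermediate
9 | (3Z)-4-[(2S)-3,6-dihydro-2H-pyran-2-yl]pent-3-en-1-ol | OCC/C=C(/C)[C@@H]1CC=CCO1 | intermediate
10 | (3Z)-4-[(2S)-3,6-dihydro-2H-pyran-2-yl]pent-3-enal | O=CC/C=C(/C)[C@@H]1CC=CCO1 | intermediate
11 | pent-3-yn-1-ol | CC#CCCO | starting material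
12 | tert-butyl(dimethyl)(pent-3-yn-1-yloxy)silane | CC#CCCO[Si](C)(C)C(C)(C)C | intermediate
13 | chloro{(2E)-5-[(tert-butyldimethylsilyl)oxy]pent-2-en-2-yl}zirconocene | C/C(=C\CCO[Si](C)(C)C(C)(C)C)[Zr](Cl)(C1C=CC=C1)C1C=CC=C1 | intermediate (not isolated)
14 | methyl{(2E)-5-[(tert-butyldimethylsilyl)oxy]pent-2-en-2-yl}zinc | C/C(=C\CCO[Si](C)(C)C(C)(C)C)[Zn]C | intermediate (not isolated)
15 | (2Z,5S,6E)-9-{[tert-butyl(dimethyl)silyl]oxy}-2-[(2S)-3,6-dihydro-2H-pyran-2-yl]-6-methylnona-2,6-dien-5-ol | CC(C)(C)[Si](C)(C)OCC/C=C(\C)[C@@H](O)C/C=C(/C)[C@@H]1CC=CCO1 | intermediate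
16 | (2R)-2-methylbutanoic acid | CC[C@@H](C)C(=O)O | starting material
17 | (2Z,5S,6E)-9-{[tert-butyl(dimethyl)silyl]oxy}-2-[(2S)-3,6-dihydro-2H-pyran-2-yl]-6-methylnona-2,6-dien-5-yl (2R)-2-methylbutanoate | CC[C@@H](C)C(=O)O[C@@H](C/C=C(/C)[C@@H]1CC=CCO1)/C(C)=C/CCO[Si](C)(C)C(C)(C)C | intermediate
18 | (2Z,5S,6E)-2-[(2S)-3,6-dihydro-2H-pyran-2-yl]-9-hydroxy-6-methylnona-2,6-dien-5-yl (2R)-2-methylbutanoate | CC[C@@H](C)C(=O)O[C@@H](C/C=C(/C)[C@@H]1CC=CCO1)/C(C)=C/CCO | intermediate
19 | (2Z,5S,6E)-2-[(2S)-3,6-dihydro-2H-pyran-2-yl]-6-methyl-9-oxonona-2,6-dien-5-yl (2R)-2-methylbutanoate | CC[C@@H](C)C(=O)O[C@@H](C/C=C(/C)[C@@H]1CC=CCO1)/C(C)=C/CC=O | intermediate (not isolated)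
20 | (3E,5S,7Z)-8-[(2S)-3,6-dihydro-2H-pyran-2-yl]-4-methyl-5-{[(2R)-2-methylbutanoyl]oxy}nona-3,7-dienoic acid | CC[C@@H](C)C(=O)O[C@@H](C/C=C(/C)[C@@H]1CC=CCO1)/C(C)=C/CC(=O)O | intermediate
21 | (3E,5S,7Z)-8-[(2S)-3,6-dihydro-2H-pyran-2-yl]-4-methyl-5-{[(2R)-2-methylbutanoyl]oxy}nona-3,7-dienoyl chloride | CC[C@@H](C)C(=O)O[C@@H](C/C=C(/C)[C@@H]1CC=CCO1)/C(C)=C/CC(=O)Cl | intermediate (not isolated)
22 | (3E,5S,7Z)-8-[(2S)-3,6-dihydro-2H-pyran-2-yl]-4-methyl-5-{[(2R)-2-methylbutanoyl]oxy}nona-1,3,7-trien-1-one (vinylketene) | CC[C@@H](C)C(=O)O[C@@H](C/C=C(/C)[C@@H]1CC=CCO1)/C(C)=C/C=C=O | intermediate (not isolated)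
23 | tricyclic cyclobutanone: (1(10)Z,4E)-cyclodecadiene fused cis at C6–C7 to the cyclobutanone C6–C12(=O)–C11–C7, itself fused cis at C7–C11 to the tetrahydropyran O–C13–C11–C7–C8–C9; H6, H7 and H11 cis; C10 and C6 on the same pyran face; (3S) ester | CC[C@@H](C)C(=O)O[C@H]1C/C=C(/C)[C@@H]3C[C@@H]2[C@H](/C=C/1C)C(=O)[C@@H]2CO3 | intermediate
24 | tricyclic lactone: as 23 with oxygen inserted between C12 and C6 (cis-fused γ-lactone on the pyran) | CC[C@@H](C)C(=O)O[C@H]1C/C=C(/C)[C@@H]3C[C@@H]2[C@H](/C=C/1C)OC(=O)[C@@H]2CO3 | intermediate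
25 | lithium C11=C12 enolate of lactone 24 | CC[C@@H](C)C(=O)O[C@H]1C/C=C(/C)[C@@H]3C[C@@H]2[C@H](/C=C/1C)OC([O-])=C2CO3.[Li+] | intermediate (not isolated)
26 | (1(10)Z,4E)-9-hydroxy-3-{[(2R)-2-methylbutanoyl]oxy}germacra-1(10),4,11(13)-trien-12,6-olide, H6 and H7 cis, C3 and C9 as in the target | CC[C@@H](C)C(=O)O[C@H]1C/C=C(/C)[C@@H](O)C[C@@H]2[C@H](/C=C/1C)OC(=O)C2=C | intermediate
27 | (3S,6R,7S,9S,11R,1(10)Z,4E)-9-hydroxy-3-{[(2R)-2-methylbutanoyl]oxy}germacra-1(10),4-dien-12,6-olide (CNP0276536.2) | CC[C@@H](C)C(=O)O[C@H]1C/C=C(/C)[C@@H](O)C[C@@H]2[C@H](/C=C/1C)OC(=O)[C@@H]2C | target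

Total step count: 17. Longest linear sequence: 16 (steps 1–8, then 10–17).

Steps most likely to fail

Step 14. The ring closure may lose to dimerisation or oligomerisation of the ketene. The vinylketene may also isomerise by a 1,5-hydrogen shift from C15 before it meets the alkene, or the β-alkoxy cyclobutanone may eliminate or epimerise at C6 under the amine at 110 °C. The fallback uses known chemistry only, sets out from 6 and comes back at 26. It gives up the cycloaddition and closes the ring at C6–C7 by the chromium-mediated Nozaki–Hiyama allylation that is standard for germacranolides. Alcohol 6 is O-alkylated with methyl 2-(bromomethyl)acrylate (NaH, THF) to the acrylate ether F1, and ring-closing metathesis (second-generation Grubbs catalyst) gives the dihydropyran ester F2, which already carries C12 on C11. Bu4NF gives the alcohol F3 and Dess–Martin oxidation the aldehyde F4. The alkenylzinc reagent made as in step 10 from commercial 4,4-diethoxybut-2-yne adds under (+)-MIB control to give the allylic alcohol F5, which is esterified with 16 (EDC·HCl, DMAP) to the ester F6. Me2BBr (CH2Cl2, −78 → 0 °C) should cleave the acetal and open the allylic ring ether at C13, giving the bromo enal F7 with the C9 hydroxyl free. CrCl2 (chromium dichloride) in THF at high dilution then joins C7 to the aldehyde carbon C6 through a chair transition state that should favour the cis product, and the hydroxy ester lactonises to 26. The route is rejoined at step 17.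

Step 16. Deprotonation may fail to discriminate the lactone from the 2-methylbutanoate, which would scramble the acyl stereocentre, or the alkoxide may add back to the methylene lactone and re-close the pyran. The fallback sets out from 24 and comes back at 26. The opening is run as an amine-mediated equilibrium with trapping instead of with a stoichiometric strong base. DBU and Et3SiCl in MeCN at 40 °C, the amidine being too weak to enolise the acyclic ester, should give the triethylsilyl ether F8, and PPTS in MeOH then frees 26.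

Step 17. Hydrogen may be delivered with poor facial selectivity, or the exocyclic alkene may migrate into the ring to the butenolide before it is reduced. The fallback sets out from 26 and comes back at 27. Hydrogenation is replaced by conjugate hydride addition with [(Ph3P)CuH]6 in wet toluene at 0 °C, where the copper enolate is protonated kinetically from the open face. No new compound is made.

Further compounds
F1 | step 14 | methyl 2-({[(4S,5Z)-8-{[tert-butyl(dimethyl)silyl]oxy}-5-methylocta-1,5-dien-4-yl]oxy}methyl)prop-2-enoate | CC(C)(C)[Si](C)(C)OCC/C=C(/C)[C@@H](OCC(=C)C(=O)OC)CC=C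
F2 | step 14 | methyl (6S)-6-[(2Z)-5-{[tert-butyl(dimethyl)silyl]oxy}pent-2-en-2-yl]-5,6-dihydro-2H-pyran-3-carboxylate | CC(C)(C)[Si](C)(C)OCC/C=C(/C)[C@@H]1CC=C(CO1)C(=O)OC
F3 | step 14 | methyl (6S)-6-[(2Z)-5-hydroxypent-2-en-2-yl]-5,6-dihydro-2H-pyran-3-carboxylate | OCC/C=C(/C)[C@@H]1CC=C(CO1)C(=O)OC
F4 | step 14 | methyl (6S)-6-[(2Z)-5-oxopent-2-en-2-yl]-5,6-dihydro-2H-pyran-3-carboxylate | O=CC/C=C(/C)[C@@H]1CC=C(CO1)C(=O)OC
F5 | step 14 | methyl (6S)-6-[(2Z,5S,6E)-8,8-diethoxy-5-hydroxy-6-methylocta-2,6-dien-2-yl]-5,6-dihydro-2H-pyran-3-carboxylate | CCOC(OCC)/C=C(\C)[C@@H](O)C/C=C(/C)[C@@H]1CC=C(CO1)C(=O)OC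
F6 | step 14 | methyl (6S)-6-[(2Z,5S,6E)-8,8-diethoxy-6-methyl-5-{[(2R)-2-methylbutanoyl]oxy}octa-2,6-dien-2-yl]-5,6-dihydro-2H-pyran-3-carboxylate | CC[C@@H](C)C(=O)O[C@@H](C/C=C(/C)[C@@H]1CC=C(CO1)C(=O)OC)/C(C)=C/C(OCC)OCC
F7 | step 14 | methyl (2Z,5S,6Z,9S,10E)-2-(bromomethyl)-5-hydroxy-6,10-dimethyl-9-{[(2R)-2-methylbutanoyl]oxy}-12-oxododeca-2,6,10-trienoate | CC[C@@H](C)C(=O)O[C@@H](C/C=C(/C)[C@@H](O)C/C=C(\CBr)C(=O)OC)/C(C)=C/C=O
F8 | step 16 | 9-O-triethylsilyl ether of 26 | CC[C@@H](C)C(=O)O[C@H]1C/C=C(/C)[C@@H](O[Si](CC)(CC)CC)C[C@@H]2[C@H](/C=C/1C)OC(=O)C2=C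
F0 | step 17 | none | none
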